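(The numbers in the tables come from a simulation from invented constants; scatter was added.)

1. A small charge of coupling partner stands in the spring flask: 0.130 M is less than the 0.200 M that 0.10 M of substrate would need, because each target on the list of suspects takes coupling partner twice. My decision is what to do to this flask at 6.0 h.

in all of them: substrate 0.10 M

| run | fresh partner | coupling partner | temperature | remark | time |
|---|---|---|---|---|---|
| spring | 0.18 M | 0.13 M | 35 °C | the very flask that is asked about, followed so far |  |
| noon | 0.18 M | 0.13 M | 41 °C | run made earlier |  |
| flask | 0.180 M | 0.130 M | 35 °C |  | 6.0 h |

| run | time / min | target / % |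
|---|---|---|
| spring | 25.0 | 17.7 |
| spring | 40.0 | 23.1 |
| spring | 60.0 | 25.2 |
| spring | 120 | 25.8 |
| spring | 180 | 25.2 |
| spring | 300 | 24.9 |
| noon | 25.0 | 23.0 |
| noon | 40.0 | 25.7 |
| noon | 60.0 | 25.9 |
| noon | 120 | 25.6 |
| noon | 180 | 26.0 |
| noon | 300 | 26.1 |

(scatter of a reading: 0.5 percentage points)

* target, in percent of the substrate first charged, at 6.0 h
* which option adds most target ("none" when 2 percentage points or less is all one gets) (alpha / epsilon / eta / gamma / none)
* target present, with what was taken out counted in, in percent of the substrate first charged, after epsilon
* target present, with what was taken out counted in, in percent of the substrate first charged, after gamma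

- target taken out counts as made
- on the list of suspects stand: substrate + coupling partner -> open intermediate; coupling partner + fresh partner -> second intermediate; open intermediate + second intermediate -> target; target <-> isomer of the product
- additions bring no volume worth counting

- alpha: at 6.0 h take out 90% of the target then present, then wait 12 h
- epsilon: change nothing and wait 12 h more
- eta: at 6.0 h add coupling partner, 100% of the amount charged, then wait 12 h
- gamma: at 6.0 h raise the temperature by 25 K, then wait 12 h

2. I replace the late spring curve by its mean. The 4 readings from 60.0 min to 300 min give 25.3%, with an error of 0.25 percentage points, the scatter divided by the root of their number.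

3. I check what the flat line costs. The last of these readings differs from the first by 0.3 points, which is less than the 0.71 points scatter of a difference, so I see no drift.

4. Scaling the mean by substrate over coupling partner gives 0.194. This target made per coupling partner charged, in moles per mole, is the coupling yield. It lies below the ceiling of 0.5 that two coupling partners per target allow.

5. The same 4 readings of the noon flask, held at 41 °C from the start, have a mean of 25.9%, which is 0.62 points above the spring mean and less than the margin of 2 points. So I expect the margin neither from waiting nor from heat. But the rise on offer is 25 K, applied at 6.0 h, and what that brings, or what taking out target brings, these readings do not show.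

6. I reckon that a second dose of coupling partner, at the same coupling yield, adds 25 points. I charge it.

7. The forecast gives 25.3% (from 24.7% to 25.9%), 25.3% after waiting and 25.7% after heating, and it chooses eta, holding that “the stall is not kinetic”.

8. The result follows.

    substrate + coupling partner → open intermediate (k = 4.80 M⁻¹ min⁻¹, Ea = 57.0 kJ mol⁻¹)
    coupling partner + fresh partner → second intermediate (k = 0.300 M⁻¹ min⁻¹, Ea = 72.0 kJ mol⁻¹)
    open intermediate + second intermediate → target (k = 0.710 M⁻¹ min⁻¹, Ea = 68.0 kJ mol⁻¹)
    target ⇌ isomer of the product (K = 0.350, k = 0.00610 min⁻¹, Ea = 104 kJ mol⁻¹, ΔH = 2.00 kJ mol⁻¹)
    (constants at 35 °C)

The spring flask gives 24.9%, a coupling yield of 0.192. It stays at 24.9% after waiting and gives 24.5% after heating, while eta adds 49 points, a coupling yield of 0.378 for that dose. At 1.41 min the half-life of coupling partner is 2.8 min by the step to open intermediate, shorter than the 13 min by the step to second intermediate. At 6.0 h open intermediate stands at 62.7% of the substrate charged, while coupling partner, the limiting reagent, stands at 0% of its own charge. The neighbour flask with 0.31 M of fresh partner reaches a coupling yield of 0.231.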